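The numbers in the tables were computed from invented constants; scatter was added.

I began with the reagent.

| flask | starting material | reagent | remark | time |
|---|---|---|---|---|
| Friday's | 0.41 M | 0.41 M | the very flask that is asked about, followed so far |  |
| Monday's | 0.82 M | 0.41 M | run made earlier |  |
| flask | 0.41 M | 0.410 M |  | 2.0 min |

- Friday's (time / s: target / %): 20.0: 24.4; 40.0: 34.8; 60.0: 38.0; 80.0: 39.2; 90.0: 38.4; 120: 38.0
- Monday's (time / s: target / %): 10.0: 13.6; 25.0: 23.6; 40.0: 27.1; 60.0: 28.5; 90.0: 30.1; 120: 27.9

(standard deviation of a reading: 0.5 percentage points)

- removed target is counted in
- what was read earlier has a scatter of 0.5 percentage points, one standard deviation
- additions bring no volume worth counting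

- elm: at 2.0 min take out 90% of the target then present, then wait 1.0 min
- larch: at 2.0 min add starting material, 50.0% of the amount charged, then wait 1.0 min
- maple: change nothing and wait 1.0 min more
- cedar: at 2.0 min add reagent, 50.0% of the amount charged, then wait 1.0 min

- target, in percent of the starting material first charged, at 2.0 min
- what to do for the largest gain in target; "none" if nothing gains more than 2 percentage points (elm / larch / maple / cedar / none)
- target present, with what was taken out counted in, in percent of the starting material first charged, after elm
- target present, with what was taken out counted in, in percent of the starting material first charged, after maple

Friday's flask and Monday's looked nearly the same: they held the same reagent, but Monday's held twice the starting material. From 60.0 s on, the readings stayed roughly level, Friday's at 38.4% and Monday's at 28.8%. Monday's reagent, the limiting reagent there, allowed a target share of half, and the level stopped below that, so I read both flasks as stopping short of their ceilings.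

For Friday's flask, the target share divided by the product of the two shares it leaves unreacted, each against the starting-material charge, came to 1.01. I called this the holding number, an equilibrium quotient in fractions of the charge. Monday's came to 1.91, twice Friday's, so I let it grow in step with the starting-material charge.

Since the asked flask is Friday's, I took 38.4% for now and for maple. After elm, with the target left behind in the flask counted, the holding number reckoned the target at 20.5%, and with the removed part the total came to 55.0%. Larch and cedar each gained 12 percentage points, so I chose elm.

The forecast gave 38.4%, elm, 53.5% and 38.4%, and its ground was to “take this as equilibrium, reached by 2 min”.

The flask gave 38.3%, elm with a gain of 7.7 points, 46.0% after elm and 34.9% after maple.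

    reagent + target → over-reaction product (k = 0.0188 /M/s)
    starting material + target → side product (k = 0.00156 /M/s)
    starting material + reagent ⇌ target + by-product (K = 1.40, k = 0.0457 /M/s)
    crystals ⇌ by-product, rate k4*(cs4 - [by-product]) while solid is left; crystals form when [by-product] > cs4 (solubility = 0.160 M, k = 0.0943 /s)

With each step taken net, target in the flask was made 5.92 times as fast as it was used up at 0.343 min, but at 2.00 min the making ran at 0.580 of the using up, so the target was on its way down. The shares then present, 44.6% of starting material and 31.7% of reagent, put the quotient at 2.71 against my holding number of 1.01. In the neighbour with 0.16 M of starting material, the number scaled to 0.395 reckons 45.4% of target; that flask held 46.1%, at a quotient of 1.09.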